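In the flask every unit of free monomer lost reappears as monomer in chains or as quenched substrate, and every initiator used begins one chain, so chain length and conversion draw on one balance.

free monomer 0.050 M; transfer agent 5.00 mM; protic impurity 0.0500 M; initiator 2.9 mM; time 30 min

    free monomer + initiator → living end + monomer in chains (k1 = 0.154 /M/s)
    free monomer + living end → monomer in chains + living end, rate k2*[living end]*[free monomer] (k2 = 0.672 /M/s)
    living end + transfer agent → dead chain (k3 = 0.211 /M/s)
    living end → dead end (k4 = 8.29 × 10⁻⁴ /s)
    protic impurity + free monomer → quenched substrate (k5 = 0.0152 /M/s)

- average number of monomer units in a chain (chains begun, living or dead) at 30 min
- part of the free monomer that has reacted at 30 min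

- the average divides the monomer in chains by the number of chains begun, living and dead together
- run time (flask): 30 min

My decision for the next run was whether to keep the initiator charge. Free monomer falls pseudo-first-order in each step that consumes it, so minus the logarithm of its remaining fraction is a sum of exposures, and I replaced each curve by its mean. With the transfer agent held at its charge, I reckoned the average life of a begun chain at 8.85 min. I counted the initiator charge as having passed through that life within the run, so the propagation constant times charge times life gave 1.03, the living-end exposure. I took the protic impurity at a mean fraction of 0.798 of its charge, which gave an impurity exposure of 1.09. Initiation added the initiator charge as a fraction of the monomer charge, 0.0580.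

My sum gave a conversion of 88.7%. Splitting that conversion by exposures, with one chain per initiator charged, gave a length of 7.65. I expected this length to read low, because the life of 8.85 min is shorter than the run, so the living ends work early. I kept the charge, because the living-end exposure and the impurity exposure stood level.

The forecast gave 8.7 units per chain and 88% of the free monomer reacted, from “A rough mental march through time”; its length exceeded mine.

The flask gave 8.82 units per chain and 88.0% of the free monomer reacted. Half of the passing of free monomer into chains was done by 5.57 min. For the neighbour flask charged with 7.2 × 10⁻⁴ M of initiator, the living-end exposure came to 0.257. Its dead end of 3.06 × 10⁻⁴ M, multiplied by the ratio of the propagation constant to the constant of the dying step, reads 0.248. That neighbour flask ended with 68.9% of its free monomer reacted and 11.9 units per chain.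

The numbers of this flask are invented, and the outcome is calculated.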